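**Plan**

1. Retrosynthesis (labdane numbering): the acetates go back to the 15,17-diol; C8–C17 is cut (carbonylation of a C7=C8 enol triflate) to an 8-ketone; ring A is then opened at C4–C5; last, C9–C11 (enolate alkylation) and C10–C1 (conjugate addition) are cut, which leaves 3-methylcyclohex-2-enone as ring B.
2. Forward: ring B is bought; the C1–C4 chain is joined at C10 and the C11–C15 side chain at C9; the ketone is desaturated to the C6=C7 enone; ring A, the only ring that is made, is closed last through C4–C5.
3. Enabling feature: C4 carries two methyl groups and can be a tertiary carbocation, and its neighbour, the ring-fusion carbon C5, is the γ-carbon of the ring B enone C6=C7–C8=O. C5 of the derived dienol ether therefore captures C4, and the same C8 carbonyl later becomes the C7=C8–C17 unit.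
4. Stereochemistry: quaternary C10 from a catalyst-controlled conjugate addition; C13 from (R)-methyl hydrogen 3-methylglutarate; C5 and C9 by base equilibration relative to C10 after ring closure.

Key step: step 8

Remark: labdane numbering (C1–C20) is used for all compounds; the two C9 epimers formed in step 4 are carried together and converge in step 8.

Step 1
Reactants: 1 (3R)-5-methoxy-3-methyl-5-oxopentanoic acid [(R)-methyl hydrogen 3-methylglutarate]
Product: 3 (4S)-4-methyloxan-2-one, via (3S)-5-hydroxy-3-methylpentanoic acid 2 (not isolated)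
Conditions: LiBH4, THF, 0 °C to 50 °C; then 2 M HCl, rt
Reagents that add atoms: none
Why: LiBH4 reduces the methyl ester but not the lithium carboxylate, and the δ-hydroxy acid lactonizes on acidification (chemoselective ester reduction, lactonization), so the ester arm becomes the future C11/C12 end while the C13 stereocentre is untouched.

Step 2
Reactants: 3 (4S)-4-methyloxan-2-one
Product: 6 methyl (3R)-5-iodo-3-methylpentanoate, via trimethylsilyl (3R)-5-iodo-3-methylpentanoate 4 (not isolated), via (3R)-5-iodo-3-methylpentanoic acid 5 (not isolated)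
Conditions: Me3SiI, CH2Cl2, reflux; then MeOH, rt
Reagents that add atoms: iodotrimethylsilane C[Si](C)(C)I; methanol CO
Why: Iodide opens the silyl-activated lactone by SN2 attack at the O–CH2 carbon and methanol then esterifies the acid under the acid present (silyl iodide lactone cleavage, Fischer esterification); the stereocentre is not involved.

Step 3
Reactants: 7 3-methylcyclohex-2-en-1-one; 8 5-bromo-2-methylpent-2-ene
Product: 11 trimethyl{[(3R)-3-methyl-3-(4-methylpent-3-en-1-yl)cyclohex-1-en-1-yl]oxy}silane, via (4-methylpent-3-en-1-yl)magnesium bromide 9 (not isolated), via bromomagnesium (3R)-3-methyl-3-(4-methylpent-3-en-1-yl)cyclohex-1-en-1-olate 10 (not isolated)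
Conditions: 8, Mg, Et2O, rt; then 7, Cu(OTf)2 (3 mol %), chiral N-mesityl-N′-(1-hydroxy-4-methylpent-2-yl)imidazolinium hexafluorophosphate (NHC precursor, 4 mol %, enantiomer that gives the 3R product), Et2O, 0 °C; then Me3SiCl, Et3N, 0 °C to rt
Reagents that add atoms: chlorotrimethylsilane C[Si](C)(C)Cl
Why: Copper-catalysed asymmetric conjugate addition of a Grignard reagent to a β-substituted cyclic enone, in which the chiral NHC–copper complex selects the enone face and so sets the quaternary C10, and O-silylation keeps the enolate regiochemistry at C9.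

Step 4
Reactants: 11 trimethyl{[(3R)-3-methyl-3-(4-methylpent-3-en-1-yl)cyclohex-1-en-1-yl]oxy}silane; 6 methyl (3R)-5-iodo-3-methylpentanoate
Product: 13 methyl (3S)-3-methyl-5-[(2R)-2-methyl-2-(4-methylpent-3-en-1-yl)-6-oxocyclohexyl]pentanoate (both C9 epimers), via lithium (3R)-3-methyl-3-(4-methylpent-3-en-1-yl)cyclohex-1-en-1-olate 12 (not isolated)
Conditions: MeLi (1.0 equiv), THF, 0 °C; then DMPU, 6, −40 °C to 0 °C
Reagents that add atoms: none
Why: MeLi cleaves the silyl enol ether to the regiodefined lithium enolate, which is alkylated at C9 by the primary iodide (SN2 enolate alkylation); C9 forms as an epimer mixture that converges in step 8 and C13 comes unchanged from 1.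

Step 5
Reactants: 13 methyl (3S)-3-methyl-5-[(2R)-2-methyl-2-(4-methylpent-3-en-1-yl)-6-oxocyclohexyl]pentanoate
Product: 15 methyl (3S)-3-methyl-5-[(6S)-6-methyl-6-(4-methylpent-3-en-1-yl)-2-oxocyclohex-3-en-1-yl]pentanoate (C9 epimers), via kinetic lithium C7=C8 enolate 14 (not isolated)
Conditions: LiN(i-Pr)2, THF, −78 °C; then PhS(Cl)=N-t-Bu, −78 °C
Reagents that add atoms: none
Why: Kinetic deprotonation occurs at the C7 methylene (C9–H is tertiary and flanked by the quaternary C10) and the enolate is dehydrogenated by the sulfinimidoyl chloride (Mukaiyama dehydrogenation) to the C6=C7 enone, the only α,β-position that carries a β-hydrogen in the ring.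

Step 6
Reactants: 15 methyl (3S)-3-methyl-5-[(6S)-6-methyl-6-(4-methylpent-3-en-1-yl)-2-oxocyclohex-3-en-1-yl]pentanoate
Product: 16 methyl (3S)-5-[(6S)-6-(4-chloro-4-methylpentyl)-6-methyl-2-oxocyclohex-3-en-1-yl]-3-methylpentanoate (C9 epimers)
Conditions: HCl (g), CH2Cl2, −30 °C
Reagents that add atoms: hydrogen chloride Cl
Why: Markovnikov hydrochlorination of the electron-rich trisubstituted C3=C4 alkene gives the tertiary chloride, the latent C4 cation, while any HCl addition to the electron-poor enone is reversed on basic work-up.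

Step 7
Reactants: 16 methyl (3S)-5-[(6S)-6-(4-chloro-4-methylpentyl)-6-methyl-2-oxocyclohex-3-en-1-yl]-3-methylpentanoate
Product: 17 methyl (3S)-5-[(6S)-2-{[tert-butyl(dimethyl)silyl]oxy}-6-(4-chloro-4-methylpentyl)-6-methylcyclohexa-2,4-dien-1-yl]-3-methylpentanoate (C9 epimers)
Conditions: t-BuMe2SiOTf, Et3N, CH2Cl2, 0 °C
Reagents that add atoms: tert-butyldimethylsilyl trifluoromethanesulfonate CC(C)(C)[Si](C)(C)OS(=O)(=O)C(F)(F)F
Why: Soft enolization of the enone (silyl triflate and amine) removes a γ-proton from C5 and gives the linear 2-silyloxy-1,3-diene, as with steroidal 4-en-3-ones, because the α′-proton at C9 is tertiary and shielded by C10 and the side chain.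

Step 8
Reactants: 17 methyl (3S)-5-[(6S)-2-{[tert-butyl(dimethyl)silyl]oxy}-6-(4-chloro-4-methylpentyl)-6-methylcyclohexa-2,4-dien-1-yl]-3-methylpentanoate
Product: 19 methyl (13S)-8-oxo-17-norlabd-6-en-15-oate (5α-H 9α-H 10β-methyl), via C5/C9-epimeric methyl (13S)-8-oxo-17-norlabd-6-en-15-oate mixture 18 (not isolated)
Conditions: TiCl4 (2.2 equiv), CH2Cl2, −78 °C to −40 °C; aq. NaHCO3; then NaOMe, MeOH, 40 °C
Reagents that add atoms: none
Why: TiCl4 abstracts chloride from C4 to give the tertiary C4 carbocation, which is captured by C5, the γ-terminus of the 2-silyloxy-1,3-diene in ring B, and loss of the silyl group as t-BuMe2SiCl returns the C6=C7–C8=O enone, so the C4–C5 bond forms with the polarity of the biosynthetic ring A closure (C4 cation, C5 π-nucleophile). The closest known reaction types are the Lewis-acid-mediated alkylation of silyl enol ethers with tertiary alkyl chlorides, the γ-selective reaction of silyl dienol ethers with carbocationic electrophiles (vinylogous Mukaiyama type) and cation–olefin cyclizations ended by a silyl enol ether. Ring A closes as a six-membered ring by C4–C5 bond formation, exo with respect to the C5=C6 bond of the diene (C6 stays outside the new ring), through a chair-like fold of C10–C1–C2–C3–C4. The only new stereocentre is C5, and since attack on the diene face syn to the tether should first give mainly the cis-fused enone, the ring fusion is set afterwards under thermodynamic control: NaOMe epimerizes C5 through the extended dienolate (C5–H is vinylogous to the C8 carbonyl) and C9 through the C8 enolate, and the fixed quaternary C10 should direct both into the trans-fused form with C4 and the C9 side chain equatorial. The step needs γ-regioselectivity, which the substrate secures because attack through C7 would require a bridged eight-membered ring and C9 is sp3 in the linear dienol ether, so only C5 can reach C4; the ester is the only other Lewis-basic group and is covered by the second equivalent of TiCl4.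

Step 9
Reactants: 19 methyl (13S)-8-oxo-17-norlabd-6-en-15-oate
Product: 21 methyl (13S)-8-{[(trifluoromethyl)sulfonyl]oxy}-17-norlabd-7-en-15-oate, via lithium C7=C8 enolate 20 (not isolated)
Conditions: LiBH(s-Bu)3, THF, −78 °C; then PhNTf2, −78 °C to 0 °C
Reagents that add atoms: N-phenylbis(trifluoromethanesulfonimide) O=S(=O)(N(c1ccccc1)S(=O)(=O)C(F)(F)F)C(F)(F)F
Why: Conjugate reduction of the β-unsubstituted enone by the hindered borohydride gives the C7=C8 enolate regiospecifically, and O-sulfonylation traps it (reductive enol triflate formation) without touching the stereocentres.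

Step 10
Reactants: 21 methyl (13S)-8-{[(trifluoromethyl)sulfonyl]oxy}-17-norlabd-7-en-15-oate
Product: 22 dimethyl (13S)-labd-7-ene-15,17-dioate
Conditions: Pd(OAc)2 (5 mol %), PPh3, CO (1 atm), MeOH, Et3N, DMF, 50 °C
Reagents that add atoms: carbon monoxide [C-]#[O+]; methanol CO
Why: Palladium-catalysed methoxycarbonylation of the enol triflate (oxidative addition, CO insertion, methanolysis) installs C17 on C8 with the C7=C8 double bond already in place.

Step 11
Reactants: 22 dimethyl (13S)-labd-7-ene-15,17-dioate
Product: 23 (13S)-labd-7-ene-15,17-diol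
Conditions: i-Bu2AlH (excess), CH2Cl2, −78 °C to 0 °C; Rochelle salt
Reagents that add atoms: none
Why: i-Bu2AlH reduces the conjugated ester to the allylic alcohol (1,2-reduction) and the saturated ester to the primary alcohol in one operation.

Step 12
Reactants: 23 (13S)-labd-7-ene-15,17-diol
Product: 24 (5S,9R,10S,13S)-labd-7-ene-15,17-diyl diacetate
Conditions: Ac2O, pyridine, DMAP (cat.), CH2Cl2, rt
Reagents that add atoms: acetic anhydride CC(=O)OC(C)=O
Why: DMAP-catalysed acetylation of both primary alcohols gives the target without affecting the trisubstituted alkene or any stereocentre.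

**Compound list**

1 | (3R)-5-methoxy-3-methyl-5-oxopentanoic acid | OC(=O)C[C@@H](C)CC(=O)OC | starting material
2 | (3S)-5-hydroxy-3-methylpentanoic acid | OC(=O)C[C@@H](C)CCO | intermediate (not isolated)
3 | (4S)-4-methyloxan-2-one | O=C1C[C@@H](C)CCO1 | intermediate
4 | trimethylsilyl (3R)-5-iodo-3-methylpentanoate | C[Si](C)(C)OC(=O)C[C@@H](C)CCI | intermediate (not isolated)
5 | (3R)-5-iodo-3-methylpentanoic acid | OC(=O)C[C@@H](C)CCI | intermediate (not isolated)
6 | methyl (3R)-5-iodo-3-methylpentanoate | COC(=O)C[C@@H](C)CCI | intermediate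
7 | 3-methylcyclohex-2-en-1-one | CC1=CC(=O)CCC1 | starting material
8 | 5-bromo-2-methylpent-2-ene | CC(C)=CCCBr | starting material
9 | (4-methylpent-3-en-1-yl)magnesium bromide | CC(C)=CCC[Mg]Br | intermediate (not isolated)
10 | bromomagnesium (3R)-3-methyl-3-(4-methylpent-3-en-1-yl)cyclohex-1-en-1-olate | Br[Mg]OC1=C[C@@](C)(CCC=C(C)C)CCC1 | intermediate (not isolated)
11 | trimethyl{[(3R)-3-methyl-3-(4-methylpent-3-en-1-yl)cyclohex-1-en-1-yl]oxy}silane | C[Si](C)(C)OC1=C[C@@](C)(CCC=C(C)C)CCC1 | intermediate
12 | lithium (3R)-3-methyl-3-(4-methylpent-3-en-1-yl)cyclohex-1-en-1-olate | [Li]OC1=C[C@@](C)(CCC=C(C)C)CCC1 | intermediate (not isolated)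
13 | methyl (3S)-3-methyl-5-[(2R)-2-methyl-2-(4-methylpent-3-en-1-yl)-6-oxocyclohexyl]pentanoate, C9 epimers | COC(=O)C[C@@H](C)CCC1C(=O)CCC[C@]1(C)CCC=C(C)C | intermediate
14 | lithium (5S)-6-[(3S)-5-methoxy-3-methyl-5-oxopentyl]-5-methyl-5-(4-methylpent-3-en-1-yl)cyclohex-1-en-1-olate (C7=C8 enolate) | COC(=O)C[C@@H](C)CCC1C(O[Li])=CCC[C@]1(C)CCC=C(C)C | intermediate (not isolated)
15 | methyl (3S)-3-methyl-5-[(6S)-6-methyl-6-(4-methylpent-3-en-1-yl)-2-oxocyclohex-3-en-1-yl]pentanoate, C9 epimers | COC(=O)C[C@@H](C)CCC1C(=O)C=CC[C@]1(C)CCC=C(C)C | intermediate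
16 | methyl (3S)-5-[(6S)-6-(4-chloro-4-methylpentyl)-6-methyl-2-oxocyclohex-3-en-1-yl]-3-methylpentanoate, C9 epimers | COC(=O)C[C@@H](C)CCC1C(=O)C=CC[C@]1(C)CCCC(C)(C)Cl | intermediate
17 | methyl (3S)-5-[(6S)-2-{[tert-butyl(dimethyl)silyl]oxy}-6-(4-chloro-4-methylpentyl)-6-methylcyclohexa-2,4-dien-1-yl]-3-methylpentanoate, C9 epimers | COC(=O)C[C@@H](C)CCC1C(O[Si](C)(C)C(C)(C)C)=CC=C[C@]1(C)CCCC(C)(C)Cl | intermediate
18 | methyl (13S)-8-oxo-17-norlabd-6-en-15-oate, mixture of C5 and C9 epimers (10β-methyl fixed) | COC(=O)C[C@@H](C)CCC1C(=O)C=CC2C(C)(C)CCC[C@]12C | intermediate (not isolated)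
19 | methyl (13S)-8-oxo-17-norlabd-6-en-15-oate (5α-H, 9α-H, 10β-methyl) | COC(=O)C[C@@H](C)CC[C@H]1C(=O)C=C[C@H]2C(C)(C)CCC[C@]12C | intermediate
20 | lithium (13S)-15-methoxy-15-oxo-17-norlabd-7-en-8-olate | COC(=O)C[C@@H](C)CC[C@H]1C(O[Li])=CC[C@H]2C(C)(C)CCC[C@]12C | intermediate (not isolated)
21 | methyl (13S)-8-{[(trifluoromethyl)sulfonyl]oxy}-17-norlabd-7-en-15-oate | COC(=O)C[C@@H](C)CC[C@H]1C(OS(=O)(=O)C(F)(F)F)=CC[C@H]2C(C)(C)CCC[C@]12C | intermediate
22 | dimethyl (13S)-labd-7-ene-15,17-dioate | COC(=O)C[C@@H](C)CC[C@H]1C(C(=O)OC)=CC[C@H]2C(C)(C)CCC[C@]12C | intermediate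
23 | (13S)-labd-7-ene-15,17-diol | OCC[C@@H](C)CC[C@H]1C(CO)=CC[C@H]2C(C)(C)CCC[C@]12C | intermediate
24 | (5S,9R,10S,13S)-labd-7-ene-15,17-diyl diacetate | CC(=O)OCC[C@@H](C)CC[C@H]1C(COC(C)=O)=CC[C@H]2C(C)(C)CCC[C@]12C | target

**Step count**

Total: 12 steps. Longest linear sequence: 11 steps (1 to 24 through steps 1, 2 and 4–12).

**Steps most likely to fail**

Step 8. What may go wrong: after the C4–C5 bond has formed, the ring fusion may not funnel to the trans series, because epimerization at C5 must pass through the extended dienolate of a proton flanked by the quaternary carbons C4 and C10 (slow γ-deprotonation, or an equilibrium that keeps cis-fused and deconjugated isomers). The fallback sets out from 18 (kept as the crude mixture) and comes back to the route at 21. The mixture is deconjugated (t-BuOK, t-BuOH/THF, 0 °C, fast AcOH quench) through its potassium dienolate F1 to methyl (13S)-8-oxo-17-norlabd-5-en-15-oate F2, in which C5 is trigonal. Hydrogen-atom-transfer hydrogenation (Mn(dpm)3, PhSiH3, t-BuOOH, i-PrOH, rt) puts hydrogen on C6 and then on the tertiary C5 radical; this should give the thermodynamically preferred trans-fused methyl (13S)-8-oxo-17-norlabdan-15-oate F3, whose C9 centre (α to the ketone) is equilibrated with NaOMe/MeOH. Kinetic deprotonation at C7 (KN(SiMe3)2, THF, −78 °C) gives the potassium C7=C8 enolate F4, and PhNTf2 converts it into 21.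

Step 4. What may go wrong: SN2 attack by the enolate carbon next to the quaternary C10 is slow, so proton exchange between enolate and product, alkylation at C7 or on oxygen, and low conversion can take over. The fallback sets out from 6 and 11 and comes back at 13. Iodide 6 is oxidized (NaHCO3, DMSO, 110 °C, Kornblum oxidation) to methyl (3S)-3-methyl-5-oxopentanoate F5. Enolate 12 (from 11 and MeLi as in step 4) adds to F5 at −78 °C (aldol addition, much less sensitive to hindrance) to give methyl (3S)-5-hydroxy-3-methyl-5-[(2R)-2-methyl-2-(4-methylpent-3-en-1-yl)-6-oxocyclohexyl]pentanoate F6. MsCl/Et3N gives its mesylate F7, and DBU eliminates this to the exocyclic enone methyl (3S)-3-methyl-5-[(2R)-2-methyl-2-(4-methylpent-3-en-1-yl)-6-oxocyclohexylidene]pentanoate F8. [(Ph3P)CuH]6 (benzene, rt) then reduces only the conjugated C9=C11 bond and gives 13.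

Step 3. What may go wrong: incomplete face discrimination in the copper-catalysed Grignard addition would leave the C10 epimer, which after step 4 is a diastereomer that is hard to remove. The fallback sets out from 9 (made from 8) and commercial 3-ethoxycyclohex-2-en-1-one and comes back at 11; it forms the C10–C20 bond last instead of the C10–C1 bond. Reagent 9 adds to the carbonyl of 3-ethoxycyclohex-2-en-1-one to give 3-ethoxy-1-(4-methylpent-3-en-1-yl)cyclohex-2-en-1-ol F9, and aqueous HCl converts it (Stork–Danheiser transposition) into 3-(4-methylpent-3-en-1-yl)cyclohex-2-en-1-one F10. Copper-catalysed asymmetric conjugate addition of Me3Al (copper thiophene-2-carboxylate, chiral biphenol-derived phosphoramidite, Et2O, −30 °C) gives the dimethylaluminium (3R)-enolate F11, and Me3SiOTf converts it into 11.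

**Further compounds**

F1 | step 8 | potassium dienolate of 18 (C8–O, C7=C8, C5=C6) | COC(=O)C[C@@H](C)CCC1C(O[K])=CC=C2C(C)(C)CCC[C@]12C
F2 | step 8 | methyl (13S)-8-oxo-17-norlabd-5-en-15-oate, C9 epimers | COC(=O)C[C@@H](C)CCC1C(=O)CC=C2C(C)(C)CCC[C@]12C
F3 | step 8 | methyl (13S)-8-oxo-17-norlabdan-15-oate | COC(=O)C[C@@H](C)CC[C@H]1C(=O)CC[C@H]2C(C)(C)CCC[C@]12C
F4 | step 8 | potassium (13S)-15-methoxy-15-oxo-17-norlabd-7-en-8-olate | COC(=O)C[C@@H](C)CC[C@H]1C(O[K])=CC[C@H]2C(C)(C)CCC[C@]12C
F5 | step 4 | methyl (3S)-3-methyl-5-oxopentanoate | COC(=O)C[C@@H](C)CC=O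
F6 | step 4 | methyl (3S)-5-hydroxy-3-methyl-5-[(2R)-2-methyl-2-(4-methylpent-3-en-1-yl)-6-oxocyclohexyl]pentanoate | COC(=O)C[C@@H](C)CC(O)C1C(=O)CCC[C@]1(C)CCC=C(C)C
F7 | step 4 | methyl (3S)-5-(methanesulfonyloxy)-3-methyl-5-[(2R)-2-methyl-2-(4-methylpent-3-en-1-yl)-6-oxocyclohexyl]pentanoate | COC(=O)C[C@@H](C)CC(OS(C)(=O)=O)C1C(=O)CCC[C@]1(C)CCC=C(C)C
F8 | step 4 | methyl (3S)-3-methyl-5-[(2R)-2-methyl-2-(4-methylpent-3-en-1-yl)-6-oxocyclohexylidene]pentanoate | COC(=O)C[C@@H](C)CC=C1C(=O)CCC[C@]1(C)CCC=C(C)C
F9 | step 3 | 3-ethoxy-1-(4-methylpent-3-en-1-yl)cyclohex-2-en-1-ol | CCOC1=CC(O)(CCC=C(C)C)CCC1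
F10 | step 3 | 3-(4-methylpent-3-en-1-yl)cyclohex-2-en-1-one | CC(C)=CCCC1=CC(=O)CCC1
F11 | step 3 | dimethylaluminium (3R)-3-methyl-3-(4-methylpent-3-en-1-yl)cyclohex-1-en-1-olate | C[Al](C)OC1=C[C@@](C)(CCC=C(C)C)CCC1
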